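**Retrosynthetic overview**
1. Target 21 is cut last at the C5–CH2 bond: C5 of azaphilone core 12 (the nucleophilic end of its vinylogous ester) adds to the o-quinone methide released from Mannich base 20 of the (3'S)-isochromanone.
2. Enabling feature of 12: its pyran ring O2–C1=C8a–C4a(=C5)–C4=C3 is the cyclic anhydro form of a cis-2-ene-1,5-dicarbonyl (C1 aldehyde, C4a=C4, C3 methyl ketone). C7 is quaternary and C5–H is α to the C6 ketone, so the open form cannot aromatize and recloses to the neutral 4-ylidene-4H-pyran.
3. C8a therefore becomes a vinyl electrophile inside a temporary 4H-1,3-dioxin ring (triflate 9, which masks the C1 aldehyde and the C8 hydroxyl), C4a≡C4 a tethered silyl alkyne, and C3 an acetyl-anion equivalent (stannane 10). One palladium-triggered cyclization/coupling forms C4a–C8a and C3–C4, and acid in the same flask closes the pyran.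
4. Ring order: temporary dioxin (bought) → carbocycle by C4a–C8a closure (6-exo-dig) → pyran (acid). The lactone ring of the other half comes from ortho-metalation, epoxide opening and lactonization.
5. Stereocentres: C7 and C8 together from one catalytic asymmetric, syn-selective Mukaiyama aldol of the dioxanone enolsilane with methyl pyruvate; C3' is bought as (S)-propylene oxide.

Key step: step 7

Remark: locants are those of the 6H-isochromen-6-one half (O2, C1, C3–C8a; precursor atoms carry the locants they acquire in 12) and primed locants those of the isochroman-1-one half; the drawn configuration is read as (7R,8S) with a trans-diol and (3'S).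

**Route**

Step 1
Reactants: 1 2,2-dimethyl-1,3-dioxan-5-one
Product: 2 2,2-dimethyl-5-[(trimethylsilyl)oxy]-4H-1,3-dioxine
Conditions: TMSOTf, Et3N, CH2Cl2, 0 °C
Reagents that add atoms: trimethylsilyl triflate, C[Si](C)(C)OS(=O)(=O)C(F)(F)F
Why: Silyl enol ether formation by soft enolization and O-silylation; the symmetric ketone can give only one enolsilane.

Step 2
Reactants: 2 dioxanone enolsilane; 3 methyl pyruvate
Product: 4 methyl (2R)-2-[(4R)-2,2-dimethyl-5-oxo-1,3-dioxan-4-yl]-2-[(trimethylsilyl)oxy]propanoate
Conditions: Cu(OTf)2 (10 mol %), (R,R)-2,2'-isopropylidenebis(4-tert-butyl-2-oxazoline) (11 mol %), THF, −78 °C; filtration through silica without acid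
Reagents that add atoms: none
Why: Copper–bis(oxazoline)-catalysed Mukaiyama aldol addition to a pyruvate ester, in which the ketoester chelates divalent copper through both carbonyl oxygens so that the tert-butyl groups expose one ketone face (this sets C7, the ligand antipode being chosen for R), the open transition state places the dioxanone oxygen syn to the new tertiary oxygen (this sets C8), and silyl transfer should release the product directly as its O-trimethylsilyl ether.

Step 3
Reactants: 4 aldol silyl ether
Product: 5 methyl (2R)-2-[(4R)-2,2-dimethyl-5-{[(trifluoromethyl)sulfonyl]oxy}-4H-1,3-dioxin-4-yl]-2-[(trimethylsilyl)oxy]propanoate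
Conditions: KN(SiMe3)2, THF, −78 °C; then PhNTf2, −78 to −20 °C
Reagents that add atoms: N-phenylbis(trifluoromethanesulfonimide), O=S(=O)(N(c1ccccc1)S(=O)(=O)C(F)(F)F)C(F)(F)F
Why: Enol triflate formation, in which the base should take a proton from the unhindered C1 methylene rather than from the C8 methine next to the quaternary carbon and the potassium enolate is O-sulfonylated, so that C7 (no α-hydrogen) and C8 (not deprotonated) keep their configuration.

Step 4
Reactants: 5 triflate ester
Product: 6 (2R)-2-[(4R)-2,2-dimethyl-5-{[(trifluoromethyl)sulfonyl]oxy}-4H-1,3-dioxin-4-yl]-2-[(trimethylsilyl)oxy]propanal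
Conditions: i-Bu2AlH, CH2Cl2, −78 °C; aq potassium sodium tartrate
Reagents that add atoms: none
Why: Partial reduction of an ester to the aldehyde through the aluminium hemiacetal that is stable at −78 °C; the enol triflate, silyl ether and acetal are not touched and the α-carbon is quaternary.

Step 5
Reactants: 6 aldehyde; 7 3-bromo-1-(trimethylsilyl)prop-1-yne
Product: 8 (2S,3RS)-2-[(4R)-2,2-dimethyl-5-{[(trifluoromethyl)sulfonyl]oxy}-4H-1,3-dioxin-4-yl]-6-(trimethylsilyl)-2-[(trimethylsilyl)oxy]hex-5-yn-3-ol (C6 epimers; same spatial arrangement at C7 as in 6, the descriptor changes by priority only)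
Conditions: Zn dust, THF, 0 °C to rt; aq NH4Cl
Reagents that add atoms: none
Why: Barbier-type propargylation, in which the allenylzinc bromide formed from 7 adds to the aldehyde with allylic transposition to give the homopropargylic alcohol; the new carbinol centre forms as an epimer mixture that is of no consequence because step 6 oxidizes it.

Step 6
Reactants: 8 homopropargylic alcohol
Product: 9 (2R)-2-[(4R)-2,2-dimethyl-5-{[(trifluoromethyl)sulfonyl]oxy}-4H-1,3-dioxin-4-yl]-6-(trimethylsilyl)-2-[(trimethylsilyl)oxy]hex-5-yn-3-one
Conditions: Dess–Martin periodinane, NaHCO3, CH2Cl2, 0 °C to rt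
Reagents that add atoms: none
Why: Dess–Martin oxidation of a secondary alcohol under buffered, base-free conditions, so that the β,γ-alkynyl ketone should not isomerize to the allenone and the quaternary C7 cannot epimerize.

Step 7
Reactants: 9 alkynyl ketone dioxinyl triflate; 10 tributyl(1-ethoxyvinyl)stannane
Product: 12 (7R,8S)-7,8-dihydroxy-3,7-dimethyl-7,8-dihydro-6H-isochromen-6-one, via bicyclic dienol ether 11 (not isolated)
Conditions: Pd(PPh3)4 (10 mol %), CuI (10 mol %), LiCl (3 equiv), THF, 60 °C, slow addition of 10; then 1 M HCl, THF, 0 °C to rt; NaHCO3 work-up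
Reagents that add atoms: water, O (carbonyl oxygen of C3 after enol ether hydrolysis; this oxygen or the former dioxin oxygen ends as O2)
Why: Oxidative addition of zerovalent palladium into the C8a–OTf bond of the dioxinyl triflate, 6-exo-dig syn-carbopalladation of the tethered C4a≡C4 silyl alkyne (C4a–C8a bond, carbocycle closed) and Stille capture of the alkenylpalladium by 10 (C3–C4 bond) should give 11; this is a cyclization–anion-capture cascade of the cyclocarbopalladation/Stille type, known for silyl alkynes and for 4H-1,3-dioxin-5-yl triflates. Aqueous acid then hydrolyses the ethoxyvinyl ether to the methyl ketone, cleaves the dioxin acetal to the C1 aldehyde and the C8 hydroxyl, removes the O-silyl group and protodesilylates C4 by way of the α-silyl ketone tautomer. The cis-2-ene-1,5-dicarbonyl so released closes the pyran ring by 6-exo-trig attack of the C3 carbonyl oxygen on the protonated C1 aldehyde (an oxa-6π closure in its enol form) and loses water, and loss of the C5 proton, acidified by the C6 ketone, leaves the neutral 4-ylidene-4H-pyran. No stereocentre is created: quaternary C7 has no α-hydrogen and C8 is not enolizable, and the syn-insertion places C3 cis to C8a as the ring closure requires. The step needs ring closure to outrun direct coupling of the triflate and exo to beat endo insertion, which the four-atom tether, the gem-disubstituted C7 and slow addition of 10 secure, and it needs carbopalladation to beat attack of the C6 carbonyl oxygen on the alkyne, which the base-free conditions favour. The bath is kept at 60 °C so that the dioxin does not undergo thermal retro-cycloaddition, and the acid is kept dilute and cold so that C8 is not ionized.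

Step 8
Reactants: 13 2,4-dimethoxytoluene
Product: 14 1-bromo-2,4-dimethoxy-5-methylbenzene
Conditions: NBS, MeCN, 0 °C to rt
Reagents that add atoms: N-bromosuccinimide, O=C1CCC(=O)N1Br
Why: Electrophilic aromatic bromination at the position para to one methoxy group and ortho to the other, the most activated and least hindered site.

Step 9
Reactants: 14 aryl bromide
Product: 15 N,N-diethyl-2,4-dimethoxy-5-methylbenzamide
Conditions: n-BuLi, THF, −78 °C; then Et2NCOCl, −78 °C to rt
Reagents that add atoms: diethylcarbamoyl chloride, CCN(CC)C(Cl)=O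
Why: Bromine–lithium exchange followed by acylation of the aryllithium with a carbamoyl chloride.

Step 10
Reactants: 15 benzamide; 16 (S)-propylene oxide
Product: 18 (3S)-6,8-dimethoxy-3,5-dimethyl-3,4-dihydro-1H-isochromen-1-one, via hydroxy amide 17 (not isolated)
Conditions: s-BuLi, TMEDA, THF, −78 °C; 16, BF3·OEt2, −78 °C; aq NH4Cl; then TsOH·H2O, toluene, 110 °C
Reagents that add atoms: none
Why: Directed ortho-metalation by the tertiary amide at its only free ortho position, Lewis-acid-assisted opening of the epoxide at its CH2 terminus (the bought stereocentre is not touched) and acid-induced lactonization through the carbinol oxygen with loss of diethylamine, hence retention at C3'.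

Step 11
Reactants: 18 dimethoxy lactone
Product: 19 (3S)-6,8-dihydroxy-3,5-dimethyl-3,4-dihydro-1H-isochromen-1-one
Conditions: BBr3, CH2Cl2, −78 °C to rt; aqueous work-up
Reagents that add atoms: none
Why: Lewis-acid cleavage of both aryl methyl ethers, which should leave the lactone and its stereocentre intact at low temperature.

Step 12
Reactants: 19 dihydroxy lactone
Product: 20 (3S)-7-[(dimethylamino)methyl]-6,8-dihydroxy-3,5-dimethyl-3,4-dihydro-1H-isochromen-1-one
Conditions: 37% aq HCHO, 40% aq Me2NH, EtOH, rt
Reagents that add atoms: formaldehyde, C=O; dimethylamine, CNC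
Why: Phenol Mannich reaction at the only unsubstituted ring position, which is ortho to both hydroxyl groups.

Step 13
Reactants: 12 azaphilone core; 20 Mannich base
Product: 21 (3S)-7-{[(7R,8S)-7,8-dihydroxy-3,7-dimethyl-6-oxo-7,8-dihydro-6H-isochromen-5-yl]methyl}-6,8-dihydroxy-3,5-dimethyl-3,4-dihydro-1H-isochromen-1-one
Conditions: 1,4-dioxane, 90 °C, N2 stream
Reagents that add atoms: none
Why: Thermal retro-Mannich loss of dimethylamine gives the o-quinone methide, which should be trapped in a Michael addition by C5 of 12 (the nucleophilic terminus of its vinylogous ester, where such isochromenones take up electrophiles), followed by rearomatization and loss of the C5 proton; no stereocentre is involved and the gas stream removes the amine.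

**Compound list**
1 | 2,2-dimethyl-1,3-dioxan-5-one | CC1(C)OCC(=O)CO1 | starting material
2 | 2,2-dimethyl-5-[(trimethylsilyl)oxy]-4H-1,3-dioxine | CC1(C)OCC(O[Si](C)(C)C)=CO1 | intermediate
3 | methyl pyruvate | CC(=O)C(=O)OC | starting material
4 | methyl (2R)-2-[(4R)-2,2-dimethyl-5-oxo-1,3-dioxan-4-yl]-2-[(trimethylsilyl)oxy]propanoate | COC(=O)[C@](C)(O[Si](C)(C)C)[C@@H](OC(C)(C)OC1)C1=O | intermediate
5 | methyl (2R)-2-[(4R)-2,2-dimethyl-5-{[(trifluoromethyl)sulfonyl]oxy}-4H-1,3-dioxin-4-yl]-2-[(trimethylsilyl)oxy]propanoate | COC(=O)[C@](C)(O[Si](C)(C)C)[C@@H](OC(C)(C)OC=1)C1OS(=O)(=O)C(F)(F)F | intermediate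
6 | (2R)-2-[(4R)-2,2-dimethyl-5-{[(trifluoromethyl)sulfonyl]oxy}-4H-1,3-dioxin-4-yl]-2-[(trimethylsilyl)oxy]propanal | O=C[C@](C)(O[Si](C)(C)C)[C@@H](OC(C)(C)OC=1)C1OS(=O)(=O)C(F)(F)F | intermediate
7 | 3-bromo-1-(trimethylsilyl)prop-1-yne | BrCC#C[Si](C)(C)C | starting material
8 | (2S,3RS)-2-[(4R)-2,2-dimethyl-5-{[(trifluoromethyl)sulfonyl]oxy}-4H-1,3-dioxin-4-yl]-6-(trimethylsilyl)-2-[(trimethylsilyl)oxy]hex-5-yn-3-ol (carbinol epimers) | C[Si](C)(C)C#CCC(O)[C@](C)(O[Si](C)(C)C)[C@@H](OC(C)(C)OC=1)C1OS(=O)(=O)C(F)(F)F | intermediate
9 | (2R)-2-[(4R)-2,2-dimethyl-5-{[(trifluoromethyl)sulfonyl]oxy}-4H-1,3-dioxin-4-yl]-6-(trimethylsilyl)-2-[(trimethylsilyl)oxy]hex-5-yn-3-one | C[Si](C)(C)C#CCC(=O)[C@](C)(O[Si](C)(C)C)[C@@H](OC(C)(C)OC=1)C1OS(=O)(=O)C(F)(F)F | intermediate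
10 | tributyl(1-ethoxyvinyl)stannane | C=C(OCC)[Sn](CCCC)(CCCC)CCCC | starting material
11 | bicyclic dienol ether: (5E,8R,8aS)-5-[2-ethoxy-1-(trimethylsilyl)prop-2-en-1-ylidene]-2,2,8-trimethyl-8-[(trimethylsilyl)oxy]-5,6,8,8a-tetrahydro-1,3-benzodioxin-7-one (ethoxyvinyl carbon cis to C4a of the benzodioxin) | C=C(OCC)/C([Si](C)(C)C)=C1/CC(=O)[C@](C)(O[Si](C)(C)C)[C@@H](OC(C)(C)OC=2)C12 | intermediate (not isolated)
12 | (7R,8S)-7,8-dihydroxy-3,7-dimethyl-7,8-dihydro-6H-isochromen-6-one | CC1=CC2=CC(=O)[C@](C)(O)[C@@H](O)C2=CO1 | intermediate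
13 | 2,4-dimethoxytoluene | Cc1ccc(OC)cc1OC | starting material
14 | 1-bromo-2,4-dimethoxy-5-methylbenzene | Cc1cc(Br)c(OC)cc1OC | intermediate
15 | N,N-diethyl-2,4-dimethoxy-5-methylbenzamide | CCN(CC)C(=O)c1cc(C)c(OC)cc1OC | intermediate
16 | (S)-propylene oxide | C[C@H]1CO1 | starting material
17 | N,N-diethyl-2-[(2S)-2-hydroxypropyl]-4,6-dimethoxy-3-methylbenzamide | C[C@H](O)Cc1c(C)c(OC)cc(OC)c1C(=O)N(CC)CC | intermediate (not isolated)
18 | (3S)-6,8-dimethoxy-3,5-dimethyl-3,4-dihydro-1H-isochromen-1-one | COc1cc(OC)c(C)c2c1C(=O)O[C@@H](C)C2 | intermediate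
19 | (3S)-6,8-dihydroxy-3,5-dimethyl-3,4-dihydro-1H-isochromen-1-one | Oc1cc(O)c(C)c2c1C(=O)O[C@@H](C)C2 | intermediate
20 | (3S)-7-[(dimethylamino)methyl]-6,8-dihydroxy-3,5-dimethyl-3,4-dihydro-1H-isochromen-1-one | CN(C)Cc1c(O)c(C)c2c(c1O)C(=O)O[C@@H](C)C2 | intermediate
21 | (3S)-7-{[(7R,8S)-7,8-dihydroxy-3,7-dimethyl-6-oxo-7,8-dihydro-6H-isochromen-5-yl]methyl}-6,8-dihydroxy-3,5-dimethyl-3,4-dihydro-1H-isochromen-1-one | CC1=CC2=C(Cc3c(O)c(C)c4c(c3O)C(=O)O[C@@H](C)C4)C(=O)[C@](C)(O)[C@@H](O)C2=CO1 | target

**Count and risks**
Total steps: 13. Longest linear sequence: 8 steps (steps 1–7 and 13).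

Steps most likely to fail:

1. Step 7. What may go wrong: direct coupling of the triflate with the stannane before ring closure, stalling of transmetalation at the hindered α-silyl alkenylpalladium, oxypalladation of the alkyne by the ketone oxygen, thermal fragmentation of the dioxin, or ionization at C8 during the acid stage with loss of configuration. The fallback separates the two bond formations; it sets out from 9 and comes back at 12. Reductive cyclocarbopalladation with hydride capture (Pd(OAc)2, PPh3, HCO2Na, DMF, 60 °C) should give the exocyclic alkenylsilane F1. Iododesilylation (NIS, MeCN, 0 °C) should give the alkenyl iodide F2, and an ordinary Stille coupling with 10 (Pd(PPh3)4, CuI, DMF, rt) the dienol ether F3. The same dilute acid treatment (1 M HCl, THF, 0 °C to rt) should then lead to 12; the alkene geometry of F3 does not matter because the enone equilibrates through its dienol before the pyran closes.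

2. Step 13. What may go wrong: addition of the liberated amine to the pyran ring, capture of the quinone methide by the enol ether double bonds in a hetero-Diels–Alder sense, or self-condensation of the quinone methide. The fallback reverses the roles of the partners; it sets out from 12 (with 19) and comes back at 21. A Mannich reaction of 12 with dimethyl(methylidene)ammonium iodide (CH2Cl2, rt) should give the C5 aminomethyl azaphilone F4. Heating F4 with phenol 19 (AcOH, 1,4-dioxane, 60 °C) should release the 5-methylidene pyrylium-type acceptor, which alkylates the free C7' position of 19 in a Friedel–Crafts sense to give 21.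

3. Step 2. What may go wrong: slow turnover or poor simple diastereoselection with the cyclic α-oxygenated enolsilane, or erosion of the facial selectivity.

**Further compounds**
F1 | step 7 | (5E,8R,8aS)-2,2,8-trimethyl-8-[(trimethylsilyl)oxy]-5-[(trimethylsilyl)methylidene]-5,6,8,8a-tetrahydro-1,3-benzodioxin-7-one | C[Si](C)(C)/C=C1\CC(=O)[C@](C)(O[Si](C)(C)C)[C@@H](OC(C)(C)OC=2)C12
F2 | step 7 | (5E,8R,8aS)-5-(iodomethylidene)-2,2,8-trimethyl-8-[(trimethylsilyl)oxy]-5,6,8,8a-tetrahydro-1,3-benzodioxin-7-one | I/C=C1\CC(=O)[C@](C)(O[Si](C)(C)C)[C@@H](OC(C)(C)OC=2)C12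
F3 | step 7 | (5E,8R,8aS)-5-(2-ethoxyprop-2-en-1-ylidene)-2,2,8-trimethyl-8-[(trimethylsilyl)oxy]-5,6,8,8a-tetrahydro-1,3-benzodioxin-7-one | C=C(OCC)/C=C1\CC(=O)[C@](C)(O[Si](C)(C)C)[C@@H](OC(C)(C)OC=2)C12
F4 | step 13 | (7R,8S)-5-[(dimethylamino)methyl]-7,8-dihydroxy-3,7-dimethyl-7,8-dihydro-6H-isochromen-6-one | CC1=CC2=C(CN(C)C)C(=O)[C@](C)(O)[C@@H](O)C2=CO1
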